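A direct plan would butanoylate 2-methylphloroglucinol A1 to 1-(2,4,6-trihydroxy-3-methylphenyl)butan-1-one A2, methylate one of the three hydroxyls, aminomethylate the free ring carbon and, by thermal loss of the amine, alkylate a second molecule of A1 to reach the diarylmethane pentaphenol A3, in which ring B (butanoyl, methoxy) is complete and ring A (trihydroxy, later pentanoyl) still has one free carbon.
Ring A would then be iodinated to the iodide A4, all five phenols would be benzylated to the pentabenzyl ether A5, the pentanoyl group would be added by a palladium-catalysed carbonylative coupling that delivers the butyl group and gives the pentabenzyl ether of the target A6, and hydrogenolysis would free the phenols.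
The mono-O-methylation would rest only on a modest acidity difference between hydroxyls, so the position of the ether would not be secured by structure.
The iodination and the five-fold benzylation (with the final debenzylation) would spend three steps without adding a skeletal atom, on an electron-rich diarylmethane prone to oxidation, ipso attack at the bridge and C-benzylation.
The carbonylative coupling would be run on the most advanced material at a hexasubstituted iodide flanked by two benzyloxy groups, where hydrodeiodination and direct butyl transfer would compete with ketone formation.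

In each benzene ring the retrosynthesis cuts the bond between the acyl-bearing carbon and a neighbouring C–OH carbon (retro-Claisen), which unravels the ring into a 3,5,7-trioxoalkanoate chain masked as a 6-(2-oxoalkyl)-2-pyranone; one pyranone (4) serves both rings.
This is possible because each ring carries oxygen on alternate carbons with the acyl group between two of them, so the six ring carbons and the acyl carbon are C1–C7 of a polyketide chain, and the two remaining ring carbons (chain C2 and C4) bear only CH3 and the CH2 bridge.
Ring B arises first (step 4); its methoxy oxygen is the C4 oxygen of the pyranone, methylated while it is the only hydroxyl in the molecule.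
The bridge is then made between the ring B ortho-quinone methide and C3 of a second pyranone, and ring A arises last (step 8), already carrying its pentanoyl group, its methyl group and the bridge.
No hydroxyl has to be singled out for methylation, and no halogenation, phenol protection or late acylation is needed; the diarylmethane core exists only in the final product.

Key step: step 8

Remark: enolisable compounds are written as one tautomer; intermediates 8 and 15 are stereoisomer mixtures at sp3 centres that vanish on aromatisation, and the target has no stereocentre.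

Step 1
Reactants: 1 methyl 3-oxopentanoate; 2 N-methoxy-N-methylacetamide
Product: 4 4-hydroxy-5,6-dimethyl-2H-pyran-2-one, via methyl 4-methyl-3,5-dioxohexanoate 3 (not isolated)
Conditions: LiN(iPr)2 (2.3 equiv), THF, −78 to 0 °C; 2 (0.9 equiv), −78 °C to rt; AcOH (2.3 equiv); then PhMe, DBU (1.5 equiv), reflux with distillation of THF; 1 M HCl wash
Reagents that add atoms: none
Why: γ-Acylation of the β-keto ester dianion by the Weinreb amide (Weinreb ketone synthesis, in which the chelated tetrahedral adduct prevents over-addition and proton exchange) should give the 3,5-dioxo ester, which DBU lactonises through its C5 enol oxygen, the standard entry to 4-hydroxy-2-pyranones.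

Step 2
Reactants: 4 4-hydroxy-5,6-dimethyl-2H-pyran-2-one
Product: 5 4-methoxy-5,6-dimethyl-2H-pyran-2-one
Conditions: Me2SO4 (1.2 equiv), K2CO3 (1.5 equiv), acetone, reflux
Reagents that add atoms: dimethyl sulfate, COS(=O)(=O)OC
Why: O-Alkylation of a vinylogous carboxylic acid with a hard methylating agent, which fixes the position of the future aryl methyl ether without any selectivity question because 4 has a single hydroxyl.

Step 3
Reactants: 5 4-methoxy-5,6-dimethyl-2H-pyran-2-one; 6 N-methoxy-N-methylbutanamide
Product: 7 4-methoxy-5-methyl-6-(2-oxopentyl)-2H-pyran-2-one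
Conditions: LiN(iPr)2 (1.1 equiv), THF, −78 °C; 6 (1.2 equiv), −78 to −20 °C; 1 M HCl
Reagents that add atoms: none
Why: Vinylogous deprotonation of the 6-methyl group, the only methyl whose anion is conjugated through C5=C6 and C3=C4 with the lactone carbonyl (the 5-methyl group is cross-conjugated), followed by Weinreb ketone synthesis.

Step 4
Reactants: 7 4-methoxy-5-methyl-6-(2-oxopentyl)-2H-pyran-2-one
Product: 9 1-(2,6-dihydroxy-4-methoxy-3-methylphenyl)butan-1-one (aspidinol), via enol ether ester 8 (not isolated)
Conditions: Mg(OMe)2 (4 equiv), MeOH, reflux, argon; then cold 1 M HCl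
Reagents that add atoms: none
Why: Biomimetic Claisen (Dieckmann-type) ring closure of a masked triketo ester, in which methoxide opens the lactone of 7 to 8, the magnesium-chelated C5/C7 diketonate attacks the ester carbon through C6, and loss of methanol with enolisation should give the arene with the already methylated pyranone C4 oxygen para to the butanoyl group and the pyranone 5-methyl group between methoxyl and hydroxyl.

Step 5
Reactants: 9 aspidinol
Product: 10 1-{3-[(dimethylamino)methyl]-2,6-dihydroxy-4-methoxy-5-methylphenyl}butan-1-one
Conditions: 37% aq. CH2O (1.2 equiv), 40% aq. Me2NH (1.5 equiv), EtOH, 0 °C to rt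
Reagents that add atoms: formaldehyde, C=O; dimethylamine, CNC
Why: Phenol Mannich reaction at the only ring carbon of 9 that bears hydrogen, which lies ortho to a free hydroxyl.

Step 6
Reactants: 4 4-hydroxy-5,6-dimethyl-2H-pyran-2-one; 11 N-methoxy-N-methylpentanamide
Product: 12 4-hydroxy-5-methyl-6-(2-oxohexyl)-2H-pyran-2-one
Conditions: LiN(iPr)2 (2.3 equiv), THF–DMPU, −78 to −20 °C; 11 (1.0 equiv), −78 to 0 °C; 1 M HCl
Reagents that add atoms: none
Why: Dianion chemistry of a 4-hydroxy-6-methyl-2-pyranone, in which the lithium salt of the 4-hydroxyl is deprotonated a second time at the 6-methyl group and this carbanion, not the delocalised oxygen anion, adds to the Weinreb amide (Weinreb ketone synthesis).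

Step 7
Reactants: 10 Mannich base of aspidinol; 12 4-hydroxy-5-methyl-6-(2-oxohexyl)-2H-pyran-2-one
Product: 14 3-[(3-butanoyl-2,4-dihydroxy-6-methoxy-5-methylphenyl)methyl]-4-hydroxy-5-methyl-6-(2-oxohexyl)-2H-pyran-2-one, via ortho-quinone methide 13 (not isolated)
Conditions: 12 (1.5 equiv), dioxane, 100 °C, argon
Reagents that add atoms: none
Why: Thermal loss of dimethylamine from the phenolic Mannich base should give the ortho-quinone methide, which is captured in a Michael addition by C3 of the 4-hydroxy-2-pyranone (a vinylogous acid far more acidic than the side-chain methylene), while ring B has no free carbon for self-condensation and no second benzene ring that could exchange the bridge is yet present.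

Step 8
Reactants: 14 bridged pyranone
Product: 16 1-[3-(3-butanoyl-2,4-dihydroxy-6-methoxy-5-methylbenzyl)-2,4,6-trihydroxy-5-methylphenyl]pentan-1-one (CNP0210501.0), via triketo ester 15 (not isolated)
Conditions: Mg(OMe)2 (8 equiv), MeOH, 50 °C to reflux, argon; then cold 1 M HCl, work-up under argon
Reagents that add atoms: none
Why: Mg(OMe)2 turns 14 into magnesium chelates and methoxide opens the lactone at C2 to the methyl 3,5,7-trioxo ester 15, whose magnesium-bound C5/C7 diketonate attacks the ester carbon C1 through C6; loss of methoxide gives a 2-acylcyclohexane-1,3,5-trione that enolises at once to ring A, which makes the sequence irreversible. The closest known reaction type is the Mg(OMe)2-induced conversion of 6-(2-oxoalkyl)-4-hydroxy- and 4-methoxy-2-pyranones (masked 3,5,7-trioxoalkanoates) into acylphloroglucinols, the same reaction as in step 4, applied here to a pyranone substituted at both C3 and C5. Ring A closes in a 6-(enolexo)-exo-trig Claisen (Dieckmann-type) mode, C6 to C1. No stereocentre is created and the two sp3 centres of 15 (C2 and C4) vanish on aromatisation, so no stereocontrol element is involved. The step needs Claisen closure (C6 to C1) to win over aldol closure (C2 to C7), retro-Claisen cleavage and retro-Michael loss of the ring B benzyl group: C2 carries the benzyl group, so an aldol adduct could not aromatise and would revert, the alkylated β-keto ester terminus is the least acidic of the three acidic sites and so stays an electrophilic ester while C6 is the most acidic, and magnesium chelation of the C5/C7 diketone both folds the chain and makes C7 a poor acceptor. Ring B, whose two phenoxides are chelated to its own ketone, is the product of these very conditions in step 4 and should be a spectator.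

**Compound list**

1 | methyl 3-oxopentanoate | CCC(=O)CC(=O)OC | starting material
2 | N-methoxy-N-methylacetamide | CC(=O)N(C)OC | starting material
3 | methyl 4-methyl-3,5-dioxohexanoate (not isolated) | CC(=O)C(C)C(=O)CC(=O)OC | intermediate
4 | 4-hydroxy-5,6-dimethyl-2H-pyran-2-one | CC1=C(C)C(O)=CC(=O)O1 | intermediate
5 | 4-methoxy-5,6-dimethyl-2H-pyran-2-one | CC1=C(C)C(OC)=CC(=O)O1 | intermediate
6 | N-methoxy-N-methylbutanamide | CCCC(=O)N(C)OC | starting material
7 | 4-methoxy-5-methyl-6-(2-oxopentyl)-2H-pyran-2-one | CCCC(=O)CC1=C(C)C(OC)=CC(=O)O1 | intermediate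
8 | methyl (2E)-3-methoxy-4-methyl-5,7-dioxodec-2-enoate (racemic at C4, not isolated) | CCCC(=O)CC(=O)C(C)/C(OC)=C\C(=O)OC | intermediate
9 | 1-(2,6-dihydroxy-4-methoxy-3-methylphenyl)butan-1-one (aspidinol) | CCCC(=O)c1c(O)cc(OC)c(C)c1O | intermediate
10 | 1-{3-[(dimethylamino)methyl]-2,6-dihydroxy-4-methoxy-5-methylphenyl}butan-1-one | CCCC(=O)c1c(O)c(CN(C)C)c(OC)c(C)c1O | intermediate
11 | N-methoxy-N-methylpentanamide | CCCCC(=O)N(C)OC | starting material
12 | 4-hydroxy-5-methyl-6-(2-oxohexyl)-2H-pyran-2-one | CCCCC(=O)CC1=C(C)C(O)=CC(=O)O1 | intermediate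
13 | 2-butanoyl-3-hydroxy-5-methoxy-4-methyl-6-methylidenecyclohexa-2,4-dien-1-one (ortho-quinone methide, not isolated) | C=C1C(=O)C(C(=O)CCC)=C(O)C(C)=C1OC | intermediate
14 | 3-[(3-butanoyl-2,4-dihydroxy-6-methoxy-5-methylphenyl)methyl]-4-hydroxy-5-methyl-6-(2-oxohexyl)-2H-pyran-2-one | CCCCC(=O)CC1=C(C)C(O)=C(Cc2c(O)c(C(=O)CCC)c(O)c(C)c2OC)C(=O)O1 | intermediate
15 | methyl 2-[(3-butanoyl-2,4-dihydroxy-6-methoxy-5-methylphenyl)methyl]-4-methyl-3,5,7-trioxoundecanoate (mixture of diastereomers, not isolated) | CCCCC(=O)CC(=O)C(C)C(=O)C(Cc1c(O)c(C(=O)CCC)c(O)c(C)c1OC)C(=O)OC | intermediate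
16 | 1-[3-(3-butanoyl-2,4-dihydroxy-6-methoxy-5-methylbenzyl)-2,4,6-trihydroxy-5-methylphenyl]pentan-1-one | CCCCC(=O)c1c(O)c(C)c(O)c(Cc2c(O)c(C(=O)CCC)c(O)c(C)c2OC)c1O | target

Total step count: 8. Longest linear sequence: 7 (steps 1, 2, 3, 4, 5, 7, 8).

Steps most likely to fail:

Step 8 (ring A closure on the bridged pyranone). The anionic lactone may open sluggishly, and the benzylated β-keto ester or the product may lose or exchange the methylene bridge by retro-Michael fragmentation in the basic medium. The fallback sets out from 12 and returns at 16, with ring formation and bridging in reverse order. Pyranone 12 alone would be treated with Mg(OMe)2 in MeOH, which by way of methyl 4-methyl-3,5,7-trioxoundecanoate F1 (not isolated) should give 1-(2,4,6-trihydroxy-3-methylphenyl)pentan-1-one F2. An excess of F2 would then be heated with Mannich base 10 in dioxane, so that ortho-quinone methide 13 is captured under neutral conditions by the only free ring carbon of F2, giving 16.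

Step 7 (capture of the quinone methide by the pyranone). Alkylation may stray to the side-chain methylene or to oxygen, a second quinone methide may add, or the adduct may cyclodehydrate between the ring B hydroxyl and C4 of the pyranone. The fallback sets out from 12 and returns at 14, with the polarity of the union reversed. Pyranone 12 would be aminomethylated (CH2O, Me2NH, EtOH) to 3-[(dimethylamino)methyl]-4-hydroxy-5-methyl-6-(2-oxohexyl)-2H-pyran-2-one F3. Heating F3 with an excess of aspidinol 9 would release 5-methyl-3-methylidene-6-(2-oxohexyl)-2H-pyran-2,4(3H)-dione F4 (not isolated), a Michael acceptor that the single nucleophilic ring carbon of 9 should capture to give 14.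

Step 6 (acylation of the pyranone dianion). The dilithio species may be poorly soluble and form incompletely, so that proton transfer from the amide or O-acylation takes over. The fallback sets out from 4 and returns at 12, with the hydroxyl masked so that a monoanion suffices. MOMCl and iPr2NEt in CH2Cl2 should give 4-(methoxymethoxy)-5,6-dimethyl-2H-pyran-2-one F5. Lithiation with LiN(iPr)2 and addition to 11 as in step 3 should give 4-(methoxymethoxy)-5-methyl-6-(2-oxohexyl)-2H-pyran-2-one F6, and HCl in MeOH would free 12.

**Further compounds**

F1 | step 8 | methyl 4-methyl-3,5,7-trioxoundecanoate | CCCCC(=O)CC(=O)C(C)C(=O)CC(=O)OC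
F2 | step 8 | 1-(2,4,6-trihydroxy-3-methylphenyl)pentan-1-one | CCCCC(=O)c1c(O)cc(O)c(C)c1O
F3 | step 7 | 3-[(dimethylamino)methyl]-4-hydroxy-5-methyl-6-(2-oxohexyl)-2H-pyran-2-one | CCCCC(=O)CC1=C(C)C(O)=C(CN(C)C)C(=O)O1
F4 | step 7 | 5-methyl-3-methylidene-6-(2-oxohexyl)-2H-pyran-2,4(3H)-dione | CCCCC(=O)CC1=C(C)C(=O)C(=C)C(=O)O1
F5 | step 6 | 4-(methoxymethoxy)-5,6-dimethyl-2H-pyran-2-one | COCOC1=CC(=O)OC(C)=C1C
F6 | step 6 | 4-(methoxymethoxy)-5-methyl-6-(2-oxohexyl)-2H-pyran-2-one | CCCCC(=O)CC1=C(C)C(OCOC)=CC(=O)O1
A1 | direct plan | 2-methylphloroglucinol (2-methylbenzene-1,3,5-triol) | Cc1c(O)cc(O)cc1O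
A2 | direct plan | 1-(2,4,6-trihydroxy-3-methylphenyl)butan-1-one | CCCC(=O)c1c(O)cc(O)c(C)c1O
A3 | direct plan | 1-{2,6-dihydroxy-4-methoxy-3-methyl-5-[(2,4,6-trihydroxy-3-methylphenyl)methyl]phenyl}butan-1-one | CCCC(=O)c1c(O)c(Cc2c(O)cc(O)c(C)c2O)c(OC)c(C)c1O
A4 | direct plan | 1-{2,6-dihydroxy-4-methoxy-3-methyl-5-[(2,4,6-trihydroxy-3-iodo-5-methylphenyl)methyl]phenyl}butan-1-one | CCCC(=O)c1c(O)c(Cc2c(O)c(I)c(O)c(C)c2O)c(OC)c(C)c1O
A5 | direct plan | 1-[2,6-bis(benzyloxy)-4-methoxy-3-methyl-5-{[2,4,6-tris(benzyloxy)-3-iodo-5-methylphenyl]methyl}phenyl]butan-1-one | Ic1c(OCc2ccccc2)c(C)c(OCc2ccccc2)c(Cc2c(OCc3ccccc3)c(C(=O)CCC)c(OCc3ccccc3)c(C)c2OC)c1OCc1ccccc1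
A6 | direct plan | 1-[2,4,6-tris(benzyloxy)-3-{[2,4-bis(benzyloxy)-3-butanoyl-6-methoxy-5-methylphenyl]methyl}-5-methylphenyl]pentan-1-one | CCCCC(=O)c1c(OCc2ccccc2)c(C)c(OCc2ccccc2)c(Cc2c(OCc3ccccc3)c(C(=O)CCC)c(OCc3ccccc3)c(C)c2OC)c1OCc1ccccc1
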